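**Retrosynthetic overview**
1. Target 15 ⇐ bis-MOM ether 14 by acetal cleavage. No ring is constructed: rings A and B are both bought as benzenes, and ring B is dearomatised once and re-aromatised in the key step.
2. 14 ⇐ quinone monoketal 8 + prenylMgCl 9 + prenyl bromide 10. The key C4'–CH2 bond uses ring B as an electrophilic, reversed-polarity ("aryl cation") equivalent of the phenol (1,2-addition, then [3,3]); the enolate is then trapped at C3' and methanol is lost.
3. The ketal carbon keeps one OMe (5'-OMe) and the carbonyl returns as 2'-OH, so the hydroquinone oxygens are never differentiated by selective methylation.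
4. 8 ⇐ para-methoxyphenol 7 (PhI(OAc)2, MeOH) ⇐ aldehyde 5 (Dakin-type oxidation).
5. 5 ⇐ SNAr of salicylate phenol 3 on 2-fluoro-3,4-dimethoxybenzaldehyde 4; 3 ⇐ methyl 2,4,6-trihydroxybenzoate 1.

Ring B numbering: C1' carries the ether oxygen, C2' the OH, C3' and C4' the prenyl groups, C5' and C6' the methoxy groups.

Assumption: the target has no stereocentre or stereogenic double bond, so the single compound drawn is the goal; stereocentres in 11–13 are transient and racemic.

**Step 1**
Reactants: 1 methyl 2,4,6-trihydroxybenzoate; 2 chloromethyl methyl ether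
Product: 3 methyl 2-hydroxy-4,6-bis(methoxymethoxy)benzoate
Conditions: MOMCl (2.2 equiv), i-Pr2NEt, CH2Cl2, 0→23 °C
Reagents that add atoms: chloromethyl methyl ether 2, COCCl
Why: Williamson-type O-alkylation with the hard electrophile MOMCl stops at the bis-ether because the last ortho-OH is hydrogen-bonded to the ester carbonyl.

**Step 2**
Reactants: 3 methyl 2-hydroxy-4,6-bis(methoxymethoxy)benzoate; 4 2-fluoro-3,4-dimethoxybenzaldehyde
Product: 5 methyl 2-(6-formyl-2,3-dimethoxyphenoxy)-4,6-bis(methoxymethoxy)benzoate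
Conditions: Cs2CO3, DMSO, 100 °C
Reagents that add atoms: 2-fluoro-3,4-dimethoxybenzaldehyde 4, COc1ccc(C=O)c(F)c1OC
Why: Nucleophilic aromatic substitution (SNAr) in which the cesium phenoxide of 3 attacks the fluorine-bearing carbon activated by the ortho formyl group and fluoride leaves from the Meisenheimer intermediate.

**Step 3**
Reactants: 5 methyl 2-(6-formyl-2,3-dimethoxyphenoxy)-4,6-bis(methoxymethoxy)benzoate
Product: 7 methyl 2-(6-hydroxy-2,3-dimethoxyphenoxy)-4,6-bis(methoxymethoxy)benzoate, via aryl formate 6 (not isolated)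
Conditions: mCPBA, CH2Cl2, 0→23 °C; aqueous wash; then K2CO3 (0.2 equiv), MeOH, 0 °C
Reagents that add atoms: mCPBA, OOC(=O)c1cccc(Cl)c1
Why: Baeyer–Villiger (Dakin-type) oxidation in which the electron-rich aryl group migrates to give formate 6, which mild methanolysis cleaves without touching the hindered methyl ester or the MOM ethers.

**Step 4**
Reactants: 7 methyl 2-(6-hydroxy-2,3-dimethoxyphenoxy)-4,6-bis(methoxymethoxy)benzoate
Product: 8 methyl 4,6-bis(methoxymethoxy)-2-[(2,3,3-trimethoxy-6-oxocyclohexa-1,4-dien-1-yl)oxy]benzoate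
Conditions: PhI(OAc)2 (1.1 equiv), MeOH, 0 °C
Reagents that add atoms: methanol, CO
Why: Oxidative dearomatisation of a para-methoxyphenol by trivalent iodine, with methanol capturing the phenoxenium-type intermediate at the methoxy-bearing para carbon to give the quinone monoketal, which makes electron-rich ring B electrophilic while storing the 5'-O-methyl group.

**Step 5 (key step)**
Reactants: 8 methyl 4,6-bis(methoxymethoxy)-2-[(2,3,3-trimethoxy-6-oxocyclohexa-1,4-dien-1-yl)oxy]benzoate; 9 prenylmagnesium chloride; 10 prenyl bromide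
Product: 14 methyl 2-[6-hydroxy-2,3-dimethoxy-4,5-bis(3-methylbut-2-en-1-yl)phenoxy]-4,6-bis(methoxymethoxy)benzoate, via magnesium alkoxide 11 (not isolated), via magnesium enolate 12 (not isolated), via diprenyl ketone 13 (not isolated)
Conditions: prenylMgCl (1.15 equiv), THF, −78→23 °C; then DMPU, prenyl bromide (1.5 equiv), 0→23 °C; then CSA (cat.), 0→23 °C
Reagents that add atoms: prenylmagnesium chloride 9, CC(C)=CC[Mg]Cl; prenyl bromide 10, CC(C)=CCBr
Why: Proposed new method: the quinone monoketal lets a prenyl carbanion bond to C4', a carbon that is itself nucleophilic in the parent phenol, because prenylMgCl adds 1,2 to the dienone carbonyl through its γ-carbon (11), the 1,5-diene CH2=CH–CMe2–C2'–C3'=C4' then undergoes an alkoxide-accelerated [3,3] shift (anionic oxy-Cope; the breaking bond is doubly allylic between two fully substituted carbons, and the other ring alkene is fully substituted and unreactive) that places a linear prenyl group on C4' and leaves enolate 12, prenyl bromide C-alkylates 12 at C3' (13), and acid triggers E1 loss of methanol from the ketal plus tautomerisation to the phenol; the closest known reaction types are the allylic Grignard 1,2-addition/facile [3,3] rearrangement of mono-protected quinones used for regiospecific quinone isoprenylation, conjugate addition–enolate trapping of enones, and acid aromatisation of quinone monoketal Michael adducts, and the racemic stereocentres of 11–13 are erased on aromatisation.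

**Step 6**
Reactants: 14 methyl 2-[6-hydroxy-2,3-dimethoxy-4,5-bis(3-methylbut-2-en-1-yl)phenoxy]-4,6-bis(methoxymethoxy)benzoate
Product: 15 methyl 2,4-dihydroxy-6-[6-hydroxy-2,3-dimethoxy-4,5-bis(3-methylbut-2-en-1-yl)phenoxy]benzoate (4-methylhydroatrovirinone)
Conditions: HCl (1.25 M in MeOH), 23→40 °C
Reagents that add atoms: none
Why: Acid-catalysed acetal exchange removes both MOM ethers as dimethoxymethane under conditions routinely tolerated by prenyl groups ortho to free phenols, and methanol as solvent keeps the ester as the methyl ester.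

**Compound list**
1 | methyl 2,4,6-trihydroxybenzoate | COC(=O)c1c(O)cc(O)cc1O | starting material
2 | chloromethyl methyl ether | COCCl | starting material
3 | methyl 2-hydroxy-4,6-bis(methoxymethoxy)benzoate | COC(=O)c1c(O)cc(OCOC)cc1OCOC | intermediate
4 | 2-fluoro-3,4-dimethoxybenzaldehyde | COc1ccc(C=O)c(F)c1OC | starting material
5 | methyl 2-(6-formyl-2,3-dimethoxyphenoxy)-4,6-bis(methoxymethoxy)benzoate | COC(=O)c1c(OCOC)cc(OCOC)cc1Oc1c(C=O)ccc(OC)c1OC | intermediate
6 | methyl 2-[6-(formyloxy)-2,3-dimethoxyphenoxy]-4,6-bis(methoxymethoxy)benzoate | COC(=O)c1c(OCOC)cc(OCOC)cc1Oc1c(OC=O)ccc(OC)c1OC | intermediate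
7 | methyl 2-(6-hydroxy-2,3-dimethoxyphenoxy)-4,6-bis(methoxymethoxy)benzoate | COC(=O)c1c(OCOC)cc(OCOC)cc1Oc1c(O)ccc(OC)c1OC | intermediate
8 | methyl 4,6-bis(methoxymethoxy)-2-[(2,3,3-trimethoxy-6-oxocyclohexa-1,4-dien-1-yl)oxy]benzoate | COC(=O)c1c(OCOC)cc(OCOC)cc1OC1=C(OC)C(OC)(OC)C=CC1=O | intermediate
9 | prenylmagnesium chloride (3-methylbut-2-en-1-ylmagnesium chloride) | CC(C)=CC[Mg]Cl | starting material
10 | prenyl bromide (1-bromo-3-methylbut-2-ene) | CC(C)=CCBr | starting material
11 | chloromagnesium alkoxide of methyl 2-{[6-hydroxy-2,3,3-trimethoxy-6-(2-methylbut-3-en-2-yl)cyclohexa-1,4-dien-1-yl]oxy}-4,6-bis(methoxymethoxy)benzoate (racemic) | COC(=O)c1c(OCOC)cc(OCOC)cc1OC1=C(OC)C(OC)(OC)C=CC1(O[Mg]Cl)C(C)(C)C=C | intermediate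
12 | methyl 2-{[6-(chloromagnesiooxy)-2,3,3-trimethoxy-4-(3-methylbut-2-en-1-yl)cyclohexa-1,5-dien-1-yl]oxy}-4,6-bis(methoxymethoxy)benzoate (racemic) | COC(=O)c1c(OCOC)cc(OCOC)cc1OC1=C(OC)C(OC)(OC)C(CC=C(C)C)C=C1O[Mg]Cl | intermediate
13 | methyl 4,6-bis(methoxymethoxy)-2-{[2,3,3-trimethoxy-4,5-bis(3-methylbut-2-en-1-yl)-6-oxocyclohex-1-en-1-yl]oxy}benzoate (racemic diastereomer mixture) | COC(=O)c1c(OCOC)cc(OCOC)cc1OC1=C(OC)C(OC)(OC)C(CC=C(C)C)C(CC=C(C)C)C1=O | intermediate
14 | methyl 2-[6-hydroxy-2,3-dimethoxy-4,5-bis(3-methylbut-2-en-1-yl)phenoxy]-4,6-bis(methoxymethoxy)benzoate | COC(=O)c1c(OCOC)cc(OCOC)cc1Oc1c(O)c(CC=C(C)C)c(CC=C(C)C)c(OC)c1OC | intermediate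
15 | methyl 2,4-dihydroxy-6-[6-hydroxy-2,3-dimethoxy-4,5-bis(3-methylbut-2-en-1-yl)phenoxy]benzoate (4-methylhydroatrovirinone) | COC(=O)c1c(O)cc(O)cc1Oc1c(O)c(CC=C(C)C)c(CC=C(C)C)c(OC)c1OC | target

**Step count and risk**
Total steps: 6. Longest linear sequence: 6 (1 → 3 → 5 → 7 → 8 → 14 → 15).

Most likely to fail, step 5 (one-flask 1,2-addition, [3,3] shift, enolate prenylation, aromatisation). The weak points are a slow rearrangement of the magnesium alkoxide and O- or double alkylation of the magnesium enolate. The fallback sets out from 8 and comes back at 14, separating the two prenylations and making the second bond by a different logic. Add 9 at −78 °C and quench cold with NH4Cl to isolate the tertiary alcohol methyl 2-{[6-hydroxy-2,3,3-trimethoxy-6-(2-methylbut-3-en-2-yl)cyclohexa-1,4-dien-1-yl]oxy}-4,6-bis(methoxymethoxy)benzoate F1. Treat F1 with KH and 18-crown-6 in THF at 0 °C (anionic oxy-Cope), then CSA in MeOH, to obtain the mono-prenyl phenol methyl 2-[6-hydroxy-2,3-dimethoxy-4-(3-methylbut-2-en-1-yl)phenoxy]-4,6-bis(methoxymethoxy)benzoate F2. The second prenyl group then enters at the arene oxidation level by ortho-C-alkylation of the sodium phenoxide (NaH, toluene, 10, 23→60 °C); the only free ortho position is C3' and the para position is blocked, which gives 14.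

Second, step 2 (SNAr between a chelated, hindered salicylate phenoxide and a fluoride deactivated by the para methoxy group). The fallback sets out from 3 and comes back at 5, with the roles of the rings exchanged. Convert 3 with Tf2O and pyridine in CH2Cl2 at 0 °C into the aryl triflate methyl 2,4-bis(methoxymethoxy)-6-{[(trifluoromethyl)sulfonyl]oxy}benzoate F3. Couple F3 with purchased 2-hydroxy-3,4-dimethoxybenzaldehyde F4 by palladium-catalysed C–O bond formation (Pd(OAc)2, t-BuXPhos, K3PO4, toluene, 100 °C) to give 5.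

Third, step 6 (Brønsted acid with a phenol ortho to a prenyl group, risk of chroman formation). The fallback sets out from 14 and comes back at 15, masking the phenol that could cyclise and cleaving the acetals without protic acid. Acetylate 14 (Ac2O, pyridine, DMAP, CH2Cl2, 23 °C) to the aryl acetate methyl 2-[6-(acetyloxy)-2,3-dimethoxy-4,5-bis(3-methylbut-2-en-1-yl)phenoxy]-4,6-bis(methoxymethoxy)benzoate F5. Remove the MOM groups by Lewis acid–thiol transacetalisation (ZnBr2, n-PrSH, CH2Cl2, 0 °C) to give methyl 2-[6-(acetyloxy)-2,3-dimethoxy-4,5-bis(3-methylbut-2-en-1-yl)phenoxy]-4,6-dihydroxybenzoate F6. Cleave the acetate with K2CO3 in MeOH at 0 °C to reach 15.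

**Further compounds**
F1 | step 5 | methyl 2-{[6-hydroxy-2,3,3-trimethoxy-6-(2-methylbut-3-en-2-yl)cyclohexa-1,4-dien-1-yl]oxy}-4,6-bis(methoxymethoxy)benzoate (racemic) | COC(=O)c1c(OCOC)cc(OCOC)cc1OC1=C(OC)C(OC)(OC)C=CC1(O)C(C)(C)C=C
F2 | step 5 | methyl 2-[6-hydroxy-2,3-dimethoxy-4-(3-methylbut-2-en-1-yl)phenoxy]-4,6-bis(methoxymethoxy)benzoate | COC(=O)c1c(OCOC)cc(OCOC)cc1Oc1c(O)cc(CC=C(C)C)c(OC)c1OC
F3 | step 2 | methyl 2,4-bis(methoxymethoxy)-6-{[(trifluoromethyl)sulfonyl]oxy}benzoate | COC(=O)c1c(OCOC)cc(OCOC)cc1OS(=O)(=O)C(F)(F)F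
F4 | step 2 | 2-hydroxy-3,4-dimethoxybenzaldehyde (purchased coupling partner) | COc1ccc(C=O)c(O)c1OC
F5 | step 6 | methyl 2-[6-(acetyloxy)-2,3-dimethoxy-4,5-bis(3-methylbut-2-en-1-yl)phenoxy]-4,6-bis(methoxymethoxy)benzoate | COC(=O)c1c(OCOC)cc(OCOC)cc1Oc1c(OC(C)=O)c(CC=C(C)C)c(CC=C(C)C)c(OC)c1OC
F6 | step 6 | methyl 2-[6-(acetyloxy)-2,3-dimethoxy-4,5-bis(3-methylbut-2-en-1-yl)phenoxy]-4,6-dihydroxybenzoate | COC(=O)c1c(O)cc(O)cc1Oc1c(OC(C)=O)c(CC=C(C)C)c(CC=C(C)C)c(OC)c1OC
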